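**Retrosynthetic overview** (chain numbered C1 = CO2H to C24; ring A = oxolane C7–C10, ring B = 1,2-dioxane C3–C6)
1. Ring B is closed last by a 6-exo peroxy-Michael addition of a (6S)-hydroperoxide onto a C2=C3 (E)-enoate; the ester is then hydrolysed.
2. The hydroperoxide comes from SN2 inversion of the erythro (6R) alcohol triflate; the hydroxy enoate comes from Wittig opening of a lactol.
3. Key C5–C6 bond: the ring A acyl chloride (C6) is coupled with a zinc homoenolate equivalent, a β-metallated propanal acetal (C3–C5), giving a 2-acyl oxolane; chelation-controlled reduction then sets C6.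
4. The triene tail is made earlier by a Z-selective Wittig reaction of a C17 ylide with (E)-hepta-2,6-dienal, before any peroxide exists.
5. Ring A is formed first, by trans-selective aerobic oxidative cyclisation with Co(modp)2 of an (R)-pent-4-en-1-ol obtained from an enantiopure terminal epoxide.

Assumption: all numbered starting materials, including the enantiopure epoxide and the organozinc solution, are taken as catalogue items.

**Route**

Step 1
Reactants: 1 pent-4-enal; 2 (triphenylphosphoranylidene)acetaldehyde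
Product: 3 (2E)-hepta-2,6-dienal
Conditions: PhMe, 80 °C, 1 in 1.5-fold excess
Reagents that add atoms: none
Why: Wittig olefination with the formyl-stabilised ylide gives the (E)-enal selectively, and the excess of 1 suppresses a second homologation.

Step 2
Reactants: 4 1-bromo-6-chlorohexane; 5 (2S)-2-(but-3-en-1-yl)oxirane
Product: 7 (5R)-12-chlorododec-1-en-5-ol, via (6-chlorohexyl)magnesium bromide 6 (not isolated)
Conditions: Mg, THF, 35 °C; then CuI (10 mol%), 5, THF, −30 → 0 °C; aq NH4Cl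
Reagents that add atoms: none
Why: Magnesium inserts only into the carbon–bromine bond and the copper-catalysed Grignard opening of the terminal epoxide (SN2 at the CH2 carbon) leaves the epoxide stereocentre untouched, so C10 is (R) directly from 5.

Step 3
Reactants: 7 (5R)-12-chlorododec-1-en-5-ol
Product: 8 [(2S,5R)-5-(7-chloroheptyl)oxolan-2-yl]methanol
Conditions: Co(modp)2 (10 mol%; modp = 1-morpholinocarbamoyl-4,4-dimethyl-1,3-pentanedionate), O2 (1 atm), tBuOOH (10 mol%), iPrOH, 55 °C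
Reagents that add atoms: dioxygen (O=O)
Why: The Mukaiyama aerobic oxidative cyclisation of a 1-substituted pent-4-en-1-ol under divalent cobalt catalysis closes ring A by 5-exo attack of the bound alkoxide on the alkene and is known to give the 2,5-trans oxolane-methanol (typically >95:5), which sets C7 as (S) relative to C10 while the primary chloride is inert.

Step 4
Reactants: 8 [(2S,5R)-5-(7-chloroheptyl)oxolan-2-yl]methanol
Product: 10 (2S,5R)-5-(7-chloroheptyl)oxolane-2-carboxylic acid, via oxolane-2-carbaldehyde 9 (not isolated)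
Conditions: TEMPO (20 mol%), PhI(OAc)2 (2.2 equiv), MeCN/H2O 1:1, rt
Reagents that add atoms: water (O)
Why: The TEMPO/PhI(OAc)2 oxidation (Epp–Widlanski) takes the primary alcohol through the aldehyde hydrate to the acid without base, so the α-alkoxy stereocentre C7 is not epimerised.

Step 5
Reactants: 10 (2S,5R)-5-(7-chloroheptyl)oxolane-2-carboxylic acid
Product: 11 {7-[(2R,5S)-5-carboxyoxolan-2-yl]heptyl}triphenylphosphonium iodide
Conditions: PPh3 (1.5 equiv), NaI (1.5 equiv), MeCN, reflux, 36 h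
Reagents that add atoms: triphenylphosphine (c1ccc(cc1)P(c1ccccc1)c1ccccc1); sodium iodide ([Na+].[I-])
Why: Finkelstein exchange to the iodide followed by SN2 quaternisation of PPh3 gives the phosphonium salt, and neither reagent touches the free acid or the stereocentres.

Step 6
Reactants: 11 {7-[(2R,5S)-5-carboxyoxolan-2-yl]heptyl}triphenylphosphonium iodide; 3 (2E)-hepta-2,6-dienal
Product: 13 (2S,5R)-5-[(7Z,9E)-tetradeca-7,9,13-trien-1-yl]oxolane-2-carboxylic acid, via sodium ylide carboxylate 12 (not isolated)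
Conditions: NaN(SiMe3)2 (2.1 equiv), THF, −78 → 0 °C; 3 (1.2 equiv), −78 °C → rt; 1 M HCl to pH 3
Reagents that add atoms: none
Why: The Z-selective Wittig reaction of the non-stabilised ylide (kinetic cis-oxaphosphetane) with the (E)-enal builds the (17Z,19E)-diene in one operation, with the carboxylate riding along as in prostaglandin Wittig chemistry and the enal geometry retained.

Step 7 (key step)
Reactants: 13 (2S,5R)-5-[(7Z,9E)-tetradeca-7,9,13-trien-1-yl]oxolane-2-carboxylic acid; 14 [2-(1,3-dioxolan-2-yl)ethyl]zinc bromide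
Product: 16 3-(1,3-dioxolan-2-yl)-1-{(2S,5R)-5-[(7Z,9E)-tetradeca-7,9,13-trien-1-yl]oxolan-2-yl}propan-1-one, via acid chloride 15 (not isolated)
Conditions: 1-chloro-N,N,2-trimethylprop-1-en-1-amine (1.1 equiv), CH2Cl2, 0 °C → rt; then 14 (1.3 equiv), Pd(PPh3)4 (5 mol%), THF, 0 °C → rt
Reagents that add atoms: none
Why: In this Negishi acylation the zinc reagent is a propanal homoenolate (d3) equivalent whose β-carbon, normally an electrophilic site, is joined under zerovalent palladium catalysis to the electrophilic acyl carbon C6, which delivers the 1,4-dioxygenated C3–C6 unit in one step under base-free conditions so that C7 cannot epimerise through a ketene or an enolate.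

Step 8
Reactants: 16 3-(1,3-dioxolan-2-yl)-1-{(2S,5R)-5-[(7Z,9E)-tetradeca-7,9,13-trien-1-yl]oxolan-2-yl}propan-1-one
Product: 18 (5R)-5-{(2S,5R)-5-[(7Z,9E)-tetradeca-7,9,13-trien-1-yl]oxolan-2-yl}oxolan-2-ol (anomer mixture), via hydroxy acetal 17 (not isolated)
Conditions: Zn(BH4)2 (1.0 equiv, Et2O solution), Et2O, −40 °C; then 1 M HCl, THF, rt
Reagents that add atoms: water (O)
Why: Chelation-controlled (Cram-chelate, Nakata–Oishi) hydride delivery from Zn(BH4)2 to the zinc-bridged chelate of the oxolane oxygen and the carbonyl, from the face of the C7–H, gives the erythro (6R) alcohol, and aqueous acid then exchanges the dioxolane for the five-membered lactol.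

Step 9
Reactants: 18 (5R)-5-{(2S,5R)-5-[(7Z,9E)-tetradeca-7,9,13-trien-1-yl]oxolan-2-yl}oxolan-2-ol; 19 methyl (triphenylphosphoranylidene)acetate
Product: 21 methyl (2E,6R)-6-hydroxy-6-{(2S,5R)-5-[(7Z,9E)-tetradeca-7,9,13-trien-1-yl]oxolan-2-yl}hex-2-enoate, via hydroxy aldehyde 20 (not isolated)
Conditions: 19 (1.5 equiv), PhCO2H (cat.), PhMe, 60 °C
Reagents that add atoms: none
Why: Wittig olefination of the ring-opened hydroxy aldehyde tautomer with the ester-stabilised ylide gives the (E)-enoate under neutral conditions, which keeps the free C6 hydroxyl from adding back in an oxa-Michael sense.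

Step 10
Reactants: 21 methyl (2E,6R)-6-hydroxy-6-{(2S,5R)-5-[(7Z,9E)-tetradeca-7,9,13-trien-1-yl]oxolan-2-yl}hex-2-enoate
Product: 23 methyl (2E,6S)-6-hydroperoxy-6-{(2S,5R)-5-[(7Z,9E)-tetradeca-7,9,13-trien-1-yl]oxolan-2-yl}hex-2-enoate, via triflate 22 (not isolated)
Conditions: Tf2O (1.2 equiv), 2,6-lutidine (1.5 equiv), CH2Cl2, −78 °C; then H2O2 (10 equiv, dry Et2O solution), KOtBu (3 equiv), THF, −40 → 0 °C; pH 7 buffer
Reagents that add atoms: hydrogen peroxide (OO)
Why: SN2 displacement of the secondary triflate by the α-effect nucleophile KOOH (sulfonate perhydrolysis of the Williams–Mosher and Salomon type) inverts C6 to the (6S)-hydroperoxide, and the large excess of H2O2 prevents dialkyl peroxide formation.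

Step 11
Reactants: 23 methyl (2E,6S)-6-hydroperoxy-6-{(2S,5R)-5-[(7Z,9E)-tetradeca-7,9,13-trien-1-yl]oxolan-2-yl}hex-2-enoate
Product: 24 methyl 2-[(3S,6S)-6-{(2S,5R)-5-[(7Z,9E)-tetradeca-7,9,13-trien-1-yl]oxolan-2-yl}-1,2-dioxan-3-yl]acetate
Conditions: Et2NH (1 equiv), CF3CH2OH, rt
Reagents that add atoms: none
Why: The base-mediated 6-exo-trig peroxy-Michael addition closes ring B through a chair transition state with both substituents equatorial, and its reversibility (retro-Michael) funnels material to the 3,6-trans isomer, which sets C3 as (S) from C6.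

Step 12
Reactants: 24 methyl 2-[(3S,6S)-6-{(2S,5R)-5-[(7Z,9E)-tetradeca-7,9,13-trien-1-yl]oxolan-2-yl}-1,2-dioxan-3-yl]acetate
Product: 26 2-[(3S,6S)-6-{(2S,5R)-5-[(7Z,9E)-tetradeca-7,9,13-trien-1-yl]oxolan-2-yl}-1,2-dioxan-3-yl]acetic acid, via lithium carboxylate 25 (not isolated)
Conditions: LiOH (3 equiv), THF/H2O 3:1, 0 °C; then 1 M HCl to pH 3, 0 °C
Reagents that add atoms: lithium hydroxide ([Li+].[OH-])
Why: Saponification of the methyl ester with LiOH at 0 °C is faster than enolisation at C2, so the β-peroxy ester does not undergo E1cB ring opening and the four stereocentres are untouched.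

**Compound list**
1 | pent-4-enal | C=CCCC=O | starting material
2 | (triphenylphosphoranylidene)acetaldehyde | O=CC=P(c1ccccc1)(c1ccccc1)c1ccccc1 | starting material
3 | (2E)-hepta-2,6-dienal | C=CCC/C=C/C=O | intermediate
4 | 1-bromo-6-chlorohexane | ClCCCCCCBr | starting material
5 | (2S)-2-(but-3-en-1-yl)oxirane | C=CCC[C@H]1CO1 | starting material
6 | (6-chlorohexyl)magnesium bromide | ClCCCCCC[Mg]Br | intermediate
7 | (5R)-12-chlorododec-1-en-5-ol | ClCCCCCCC[C@@H](O)CCC=C | intermediate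
8 | [(2S,5R)-5-(7-chloroheptyl)oxolan-2-yl]methanol | ClCCCCCCC[C@@H]1CC[C@@H](CO)O1 | intermediate
9 | (2S,5R)-5-(7-chloroheptyl)oxolane-2-carbaldehyde | ClCCCCCCC[C@@H]1CC[C@@H](C=O)O1 | intermediate
10 | (2S,5R)-5-(7-chloroheptyl)oxolane-2-carboxylic acid | ClCCCCCCC[C@@H]1CC[C@@H](C(=O)O)O1 | intermediate
11 | {7-[(2R,5S)-5-carboxyoxolan-2-yl]heptyl}triphenylphosphonium iodide | [I-].c1ccccc1[P+](c1ccccc1)(c1ccccc1)CCCCCCC[C@@H]1CC[C@@H](C(=O)O)O1 | intermediate
12 | sodium (2S,5R)-5-[7-(triphenylphosphoranylidene)heptyl]oxolane-2-carboxylate | [Na+].c1ccccc1P(c1ccccc1)(c1ccccc1)=CCCCCCC[C@@H]1CC[C@@H](C(=O)[O-])O1 | intermediate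
13 | (2S,5R)-5-[(7Z,9E)-tetradeca-7,9,13-trien-1-yl]oxolane-2-carboxylic acid | C=CCC/C=C/C=C\CCCCCC[C@@H]1CC[C@@H](C(=O)O)O1 | intermediate
14 | [2-(1,3-dioxolan-2-yl)ethyl]zinc bromide | Br[Zn]CCC1OCCO1 | starting material
15 | (2S,5R)-5-[(7Z,9E)-tetradeca-7,9,13-trien-1-yl]oxolane-2-carbonyl chloride | C=CCC/C=C/C=C\CCCCCC[C@@H]1CC[C@@H](C(=O)Cl)O1 | intermediate
16 | 3-(1,3-dioxolan-2-yl)-1-{(2S,5R)-5-[(7Z,9E)-tetradeca-7,9,13-trien-1-yl]oxolan-2-yl}propan-1-one | C=CCC/C=C/C=C\CCCCCC[C@@H]1CC[C@@H](C(=O)CCC2OCCO2)O1 | intermediate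
17 | (1R)-3-(1,3-dioxolan-2-yl)-1-{(2S,5R)-5-[(7Z,9E)-tetradeca-7,9,13-trien-1-yl]oxolan-2-yl}propan-1-ol | C=CCC/C=C/C=C\CCCCCC[C@@H]1CC[C@@H]([C@H](O)CCC2OCCO2)O1 | intermediate
18 | (5R)-5-{(2S,5R)-5-[(7Z,9E)-tetradeca-7,9,13-trien-1-yl]oxolan-2-yl}oxolan-2-ol | C=CCC/C=C/C=C\CCCCCC[C@@H]1CC[C@@H]([C@H]2CCC(O)O2)O1 | intermediate
19 | methyl (triphenylphosphoranylidene)acetate | COC(=O)C=P(c1ccccc1)(c1ccccc1)c1ccccc1 | starting material
20 | (4R)-4-hydroxy-4-{(2S,5R)-5-[(7Z,9E)-tetradeca-7,9,13-trien-1-yl]oxolan-2-yl}butanal | C=CCC/C=C/C=C\CCCCCC[C@@H]1CC[C@@H]([C@H](O)CCC=O)O1 | intermediate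
21 | methyl (2E,6R)-6-hydroxy-6-{(2S,5R)-5-[(7Z,9E)-tetradeca-7,9,13-trien-1-yl]oxolan-2-yl}hex-2-enoate | C=CCC/C=C/C=C\CCCCCC[C@@H]1CC[C@@H]([C@H](O)CC/C=C/C(=O)OC)O1 | intermediate
22 | methyl (2E,6R)-6-{(2S,5R)-5-[(7Z,9E)-tetradeca-7,9,13-trien-1-yl]oxolan-2-yl}-6-[(trifluoromethanesulfonyl)oxy]hex-2-enoate | C=CCC/C=C/C=C\CCCCCC[C@@H]1CC[C@@H]([C@H](OS(=O)(=O)C(F)(F)F)CC/C=C/C(=O)OC)O1 | intermediate
23 | methyl (2E,6S)-6-hydroperoxy-6-{(2S,5R)-5-[(7Z,9E)-tetradeca-7,9,13-trien-1-yl]oxolan-2-yl}hex-2-enoate | C=CCC/C=C/C=C\CCCCCC[C@@H]1CC[C@@H]([C@@H](OO)CC/C=C/C(=O)OC)O1 | intermediate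
24 | methyl 2-[(3S,6S)-6-{(2S,5R)-5-[(7Z,9E)-tetradeca-7,9,13-trien-1-yl]oxolan-2-yl}-1,2-dioxan-3-yl]acetate | C=CCC/C=C/C=C\CCCCCC[C@@H]1CC[C@@H]([C@@H]2CC[C@@H](CC(=O)OC)OO2)O1 | intermediate
25 | lithium 2-[(3S,6S)-6-{(2S,5R)-5-[(7Z,9E)-tetradeca-7,9,13-trien-1-yl]oxolan-2-yl}-1,2-dioxan-3-yl]acetate | [Li+].C=CCC/C=C/C=C\CCCCCC[C@@H]1CC[C@@H]([C@@H]2CC[C@@H](CC(=O)[O-])OO2)O1 | intermediate
26 | 2-[(3S,6S)-6-{(2S,5R)-5-[(7Z,9E)-tetradeca-7,9,13-trien-1-yl]oxolan-2-yl}-1,2-dioxan-3-yl]acetic acid | C=CCC/C=C/C=C\CCCCCC[C@@H]1CC[C@@H]([C@@H]2CC[C@@H](CC(=O)O)OO2)O1 | target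

**Step count and risks**
Total steps: 12. Longest linear sequence: 11 (steps 2 to 12, from 4 and 5); step 1 is the only side branch.

In the fallbacks, Ox stands for the (2S,5R)-5-[(7Z,9E)-tetradeca-7,9,13-trien-1-yl]oxolan-2-yl group.

Most likely to fail, first: the perhydrolysis of triflate 22 in step 10. The leaving group sits next to the oxolane oxygen, so ring expansion through an oxonium ion, elimination, or attack of hydroperoxide on the enoate can compete. The fallback puts the hydroperoxide in before any Michael acceptor or ester exists. It sets out from 17, isolated by leaving out the acid stage of step 8. Tf2O and 2,6-lutidine give (1R)-3-(1,3-dioxolan-2-yl)-1-Ox-propyl trifluoromethanesulfonate F3, which can be exposed to a larger excess of KOOH/H2O2 to give the inverted 2-[(3S)-3-hydroperoxy-3-Ox-propyl]-1,3-dioxolane F4. AcOH/H2O/THF then closes the peroxy hemiacetal (6S)-6-Ox-1,2-dioxan-3-ol F5. Wittig olefination of F5 with 19 (PhMe, rt) opens it to 23, where the route is rejoined before step 11.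

Second: the key acylation in step 7. The α-alkoxy acyl-palladium species may lose CO, or transmetalation of the acetal-bearing zinc reagent may be slow. The fallback makes the same C5–C6 bond by a catalyst-free acyl substitution on a chelated amide. It sets out from 13: EDC·HCl, MeNHOMe·HCl and N-methylmorpholine give the Weinreb amide (2S,5R)-N-methoxy-N-methyl-5-[(7Z,9E)-tetradeca-7,9,13-trien-1-yl]oxolane-2-carboxamide F1. The Grignard form of the homoenolate equivalent, [2-(1,3-dioxolan-2-yl)ethyl]magnesium bromide F2 (from 2-(2-bromoethyl)-1,3-dioxolane and Mg in THF below 30 °C), adds once at −20 °C and gives 16, where the route is rejoined.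

Third: the saponification in step 12. Hydroxide may open ring B by E1cB elimination across C2–C3 or trigger Kornblum–DeLaMare fragmentation. The fallback unmasks the acid without base by changing the ester. It sets out from 18: Wittig olefination with allyl (triphenylphosphoranylidene)acetate gives prop-2-en-1-yl (2E,6R)-6-hydroxy-6-Ox-hex-2-enoate F6. The chemistry of steps 10 and 11 carries it through the triflate prop-2-en-1-yl (2E,6R)-6-Ox-6-[(trifluoromethanesulfonyl)oxy]hex-2-enoate F7 and the hydroperoxide prop-2-en-1-yl (2E,6S)-6-hydroperoxy-6-Ox-hex-2-enoate F8 to the allyl ester prop-2-en-1-yl 2-[(3S,6S)-6-Ox-1,2-dioxan-3-yl]acetate F9. Pd(PPh3)4 (5 mol%) and morpholine in THF at 0 °C then transfer the allyl group to the amine and give 26 directly.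

**Further compounds**
F1 | step 7 | (2S,5R)-N-methoxy-N-methyl-5-[(7Z,9E)-tetradeca-7,9,13-trien-1-yl]oxolane-2-carboxamide | C=CCC/C=C/C=C\CCCCCC[C@@H]1CC[C@@H](C(=O)N(C)OC)O1
F2 | step 7 | [2-(1,3-dioxolan-2-yl)ethyl]magnesium bromide | Br[Mg]CCC1OCCO1
F3 | step 10 | (1R)-3-(1,3-dioxolan-2-yl)-1-{(2S,5R)-5-[(7Z,9E)-tetradeca-7,9,13-trien-1-yl]oxolan-2-yl}propyl trifluoromethanesulfonate | C=CCC/C=C/C=C\CCCCCC[C@@H]1CC[C@@H]([C@H](OS(=O)(=O)C(F)(F)F)CCC2OCCO2)O1
F4 | step 10 | 2-[(3S)-3-hydroperoxy-3-{(2S,5R)-5-[(7Z,9E)-tetradeca-7,9,13-trien-1-yl]oxolan-2-yl}propyl]-1,3-dioxolane | C=CCC/C=C/C=C\CCCCCC[C@@H]1CC[C@@H]([C@@H](OO)CCC2OCCO2)O1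
F5 | step 10 | (6S)-6-{(2S,5R)-5-[(7Z,9E)-tetradeca-7,9,13-trien-1-yl]oxolan-2-yl}-1,2-dioxan-3-ol | C=CCC/C=C/C=C\CCCCCC[C@@H]1CC[C@@H]([C@@H]2CCC(O)OO2)O1
F6 | step 12 | prop-2-en-1-yl (2E,6R)-6-hydroxy-6-{(2S,5R)-5-[(7Z,9E)-tetradeca-7,9,13-trien-1-yl]oxolan-2-yl}hex-2-enoate | C=CCC/C=C/C=C\CCCCCC[C@@H]1CC[C@@H]([C@H](O)CC/C=C/C(=O)OCC=C)O1
F7 | step 12 | prop-2-en-1-yl (2E,6R)-6-{(2S,5R)-5-[(7Z,9E)-tetradeca-7,9,13-trien-1-yl]oxolan-2-yl}-6-[(trifluoromethanesulfonyl)oxy]hex-2-enoate | C=CCC/C=C/C=C\CCCCCC[C@@H]1CC[C@@H]([C@H](OS(=O)(=O)C(F)(F)F)CC/C=C/C(=O)OCC=C)O1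
F8 | step 12 | prop-2-en-1-yl (2E,6S)-6-hydroperoxy-6-{(2S,5R)-5-[(7Z,9E)-tetradeca-7,9,13-trien-1-yl]oxolan-2-yl}hex-2-enoate | C=CCC/C=C/C=C\CCCCCC[C@@H]1CC[C@@H]([C@@H](OO)CC/C=C/C(=O)OCC=C)O1
F9 | step 12 | prop-2-en-1-yl 2-[(3S,6S)-6-{(2S,5R)-5-[(7Z,9E)-tetradeca-7,9,13-trien-1-yl]oxolan-2-yl}-1,2-dioxan-3-yl]acetate | C=CCC/C=C/C=C\CCCCCC[C@@H]1CC[C@@H]([C@@H]2CC[C@@H](CC(=O)OCC=C)OO2)O1
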